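**Retrosynthetic overview**

1. In germacrane numbering the target is a ten-membered carbocycle (C1–C10) bridged by the C1–O–C4 oxolane and fused at C6/C7 to an E-5-ylidene butenolide (O–C6=C5, C7=C11, C12=O). The last disconnections are C1 hemiketal ⇒ methyl ketal, C13 acetate ⇒ silyl ether and C8 ester ⇒ C8 alcohol.
2. Key disconnection C7–C8 (Nozaki–Hiyama–Kishi). The feature it rests on: the C8 carbinol carbon is bonded directly to the butenolide β-carbon C7, and C5 and C10 leave the oxolane ring (C1, C2, C3, C4, O) from the same face, so a C7 enol triflate and a C8 aldehyde held on that oxolane close the carbocycle.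
3. Precursor ⇒ E-ylidene tetronate triflate ⇐ Z isomer (photoisomerisation) ⇐ vinylogous aldol condensation of allyl tetronate with the C5 aldehyde. C13 comes from C11 lithiation and formaldehyde.
4. Oxolane ketal aldehyde ⇒ (R)-linalool (C4) and E-crotylboronate (C10): selective ozonolysis, anti-crotylboration, hydroboration, oxidation, ketalisation, second ozonolysis.
5. Ring order: oxolane ketal (step 7), butenolide brought in as the tetronate (step 10), ten-membered carbocycle (step 17), hemiketal unveiled last (step 23).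

Key step: step 17

Remark: germacrane numbering is used for all intermediates; the methyl ketal anomer needed is the one with the C10 chain cis to C5, and it is assumed to be separable from its C1 epimer.

**Route**

Step 1
Reactants: 1 (R)-linalool
Product: 2 (R)-linalool triethylsilyl ether
Conditions: TESOTf, 2,6-lutidine, CH2Cl2, −78 → 0 °C
Reagents that add atoms: triethylsilyl trifluoromethanesulfonate, CC[Si](CC)(CC)OS(=O)(=O)C(F)(F)F
Why: Silylation of the tertiary allylic alcohol with the silyl triflate keeps the C4 hydroxyl from closing to a lactol once the C1 aldehyde is freed, and the C4 stereocentre of the starting material is not touched.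

Step 2
Reactants: 2 (R)-linalool triethylsilyl ether
Product: 4 (4R)-4-methyl-4-[(triethylsilyl)oxy]hex-5-enal, via ozonide 3 (not isolated)
Conditions: O3, CH2Cl2, −78 °C, to the end-point of Sudan Red 7B; then PPh3, −78 °C → rt
Reagents that add atoms: ozone, O=[O+][O-]
Why: Chemoselective ozonolysis with reductive work-up, in which the electron-rich trisubstituted alkene should react far faster than the vinyl group, which is monosubstituted, sits on a quaternary carbon and is deactivated by the allylic silyloxy group.

Step 3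
Reactants: 4 (4R)-4-methyl-4-[(triethylsilyl)oxy]hex-5-enal; 5 (E)-crotylboronic acid pinacol ester
Product: 6 (3R,4S,7R)-3,7-dimethyl-7-[(triethylsilyl)oxy]nona-1,8-dien-4-ol
Conditions: (R)-TRIP phosphoric acid (5 mol%), toluene, −30 °C; aq. NaHCO3 work-up
Reagents that add atoms: none
Why: Brønsted-acid-catalysed crotylboration through a closed chair transition state, in which the E boronate fixes the anti relationship of C1–OH and C10–CH3 and the R acid is expected to direct addition to the Re face of the aldehyde, which sets C10 as R (C1 is oxidised later, so only C10 is carried on).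

Step 4
Reactants: 6 (3R,4S,7R)-3,7-dimethyl-7-[(triethylsilyl)oxy]nona-1,8-dien-4-ol
Product: 8 (3R,4S,7R)-3,7-dimethyl-7-[(triethylsilyl)oxy]non-8-ene-1,4-diol, via borane adduct 7 (not isolated)
Conditions: 9-BBN (2.2 equiv), THF, 0 °C → rt; then NaOH, H2O2, 0 °C
Reagents that add atoms: hydrogen peroxide, OO
Why: Anti-Markovnikov hydroboration–oxidation, in which the dialkylborane should take the vinyl group on the secondary carbon C10 and leave the vinyl group on the quaternary, silyloxy-bearing C4, which is both more hindered and inductively deactivated.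

Step 5
Reactants: 8 (3R,4S,7R)-3,7-dimethyl-7-[(triethylsilyl)oxy]non-8-ene-1,4-diol
Product: 9 C8 4-methoxybenzyl ether of diol 8
Conditions: NaH (1.05 equiv), 4-methoxybenzyl chloride, Bu4NI (cat.), THF/DMF, 0 °C
Reagents that add atoms: 4-methoxybenzyl chloride, COc1ccc(CCl)cc1
Why: Williamson etherification under kinetic control, in which the primary C8 alkoxide should be alkylated much faster than the secondary C1 alkoxide next to the methyl-branched C10; this ether survives acid, base and organolithium reagents and is later removed oxidatively without acid.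

Step 6
Reactants: 9 C8 4-methoxybenzyl ether
Product: 10 C1 ketone (3R,7R)-1-[(4-methoxyphenyl)methoxy]-3,7-dimethyl-7-[(triethylsilyl)oxy]non-8-en-4-one
Conditions: Dess–Martin periodinane, NaHCO3, CH2Cl2, 0 °C → rt
Reagents that add atoms: none
Why: Dess–Martin oxidation under buffered, non-enolising conditions converts the C1 carbinol into the ketone without epimerising the adjacent C10 stereocentre.

Step 7
Reactants: 10 C1 ketone
Product: 11 (2R,5S)-2-ethenyl-5-methoxy-5-[(2R)-4-[(4-methoxyphenyl)methoxy]butan-2-yl]-2-methyloxolane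
Conditions: camphorsulfonic acid (cat.), MeOH, 0 °C → rt; Et3N quench
Reagents that add atoms: methanol, CO
Why: Acid-catalysed methanolysis removes the tertiary silyl ether, the freed C4 hydroxyl closes on the C1 ketone and methanol traps the cyclic oxocarbenium ion as the mixed methyl ketal; C1 forms under thermodynamic control as both anomers, so the 5S anomer (C10 chain cis to the vinyl group) is separated and the other is returned to the same conditions.

Step 8
Reactants: 11 vinyl oxolane methyl ketal
Product: 13 (2R,5S)-5-methoxy-5-[(2R)-4-[(4-methoxyphenyl)methoxy]butan-2-yl]-2-methyloxolane-2-carbaldehyde, via ozonide 12 (not isolated)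
Conditions: O3, CH2Cl2, −78 °C, to the end-point of Sudan Red 7B; then PPh3
Reagents that add atoms: ozone, O=[O+][O-]
Why: Ozonolysis of the remaining vinyl group with reductive work-up gives the non-enolisable α-alkoxy aldehyde at C5, and the ketal and the aryl ether should survive if ozone is stopped at the end-point.

Step 9
Reactants: 14 tetronic acid
Product: 15 allyl tetronate, 4-(prop-2-en-1-yloxy)furan-2(5H)-one
Conditions: allyl alcohol, TsOH·H2O (cat.), toluene, reflux, Dean–Stark
Reagents that add atoms: allyl alcohol, C=CCO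
Why: Acid-catalysed vinylogous Fischer esterification of the enolic hydroxyl with removal of water; the allyl group is chosen because zerovalent palladium can later remove it under neutral conditions that the ketal tolerates.

Step 10
Reactants: 15 allyl tetronate; 13 oxolane C5 aldehyde
Product: 17 C5 aldol adduct (diastereomer mixture at C5 and C6), via lithium dienolate 16 (not isolated)
Conditions: LiN(iPr)2, THF, −78 °C; then 13, −78 °C; aq. work-up
Reagents that add atoms: none
Why: Vinylogous aldol addition in which the amide base removes the γ-proton of the tetronate and the lithium dienolate adds through C6 to the aldehyde; the two new stereocentres (C5, C6) are not controlled because both become sp2 in the next step.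

Step 11
Reactants: 17 C5 aldol adduct
Product: 19 Z-ylidene allyl tetronate, via C5 mesylate 18 (not isolated)
Conditions: MsCl, Et3N, CH2Cl2, 0 °C; then DBU, 0 °C → rt
Reagents that add atoms: none
Why: Mesylation followed by E1cB elimination through the C6 dienolate gives the conjugated enol lactone; because the acidic C6–H routes the reaction through the planar dienolate, the less congested Z alkene (C4 syn to the ring oxygen) is expected, and the geometry is corrected in step 14.

Step 12
Reactants: 19 Z-ylidene allyl tetronate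
Product: 22 Z-ylidene tetronate C13 triethylsilyl ether, via C11 alkenyllithium 20 (not isolated), via C13 lithium alkoxide 21 (not isolated)
Conditions: LiN(iPr)2, THF, −78 °C; then HCHO (gas, from cracked paraformaldehyde); then TESCl, −78 → 0 °C
Reagents that add atoms: formaldehyde, C=O; chlorotriethylsilane, CC[Si](Cl)(CC)CC
Why: Deprotonation of the vinylic C11–H of the 5-ylidene tetronate (the most acidic site once C6 is sp2), hydroxymethylation and silylation in one flask; a silyl ether is installed because a tetronate anion bearing a 3-acyloxymethyl group would expel the carboxylate in step 13, so the acetate is introduced only after ring closure.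

Step 13
Reactants: 22 Z-ylidene tetronate C13 triethylsilyl ether
Product: 24 Z-ylidene C7 enol triflate, via triethylammonium tetronate 23 (not isolated)
Conditions: Pd(PPh3)4 (5 mol%), HCO2H, Et3N, THF, rt; evaporate; then Tf2O, 2,6-lutidine, CH2Cl2, −78 °C
Reagents that add atoms: trifluoromethanesulfonic anhydride, O=S(=O)(OS(=O)(=O)C(F)(F)F)C(F)(F)F
Why: Tsuji–Trost-type deallylation in which zerovalent palladium ionises the allyl vinylogous ester and formate reduces the allyl fragment to propene, followed by O-sulfonylation of the tetronate to the vinylogous acyl triflate, all without an acidic step that could disturb the ketal.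

Step 14
Reactants: 24 Z-ylidene C7 enol triflate
Product: 25 E-ylidene C7 enol triflate
Conditions: thioxanthone (10 mol%), 395 nm LED, degassed MeCN, rt; E isomer separated, Z isomer re-irradiated
Reagents that add atoms: none
Why: Triplet-sensitised E/Z photoisomerisation of the exocyclic enol-lactone alkene, a known behaviour of 5-ylidenebutenolides, gives a photostationary mixture from which the contra-thermodynamic E isomer (C4 syn to C7, as the ring closure requires) should be separable while the Z isomer is recycled.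

Step 15
Reactants: 25 E-ylidene C7 enol triflate
Product: 26 E-ylidene triflate C8 alcohol
Conditions: DDQ, CH2Cl2/pH 7 phosphate buffer, 0 °C
Reagents that add atoms: none
Why: Oxidative cleavage of the 4-methoxybenzyl ether by electron transfer to DDQ under neutral conditions that spare the enol triflate, the silyl ether and the methyl ketal; the buffer is there to keep the freed γ-hydroxyl from exchanging into the ketal.

Step 16
Reactants: 26 E-ylidene triflate C8 alcohol
Product: 27 E-ylidene triflate C8 aldehyde (cyclisation precursor)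
Conditions: Dess–Martin periodinane, NaHCO3, CH2Cl2, 0 °C
Reagents that add atoms: none
Why: Buffered Dess–Martin oxidation of the primary alcohol gives the C8 aldehyde without acid, and the C10 stereocentre is β to the new carbonyl and not at risk.

Step 17
Reactants: 27 E-ylidene triflate C8 aldehyde
Product: 28 (1S,4R,5E,8S,10R)-1,4-epoxy-8-hydroxy-1-methoxy-13-[(triethylsilyl)oxy]germacra-5,7(11)-dien-12,6-olide
Conditions: CrCl2 (8 equiv), NiCl2 (2 mol%), degassed DMF, rt, 27 added over 12 h to a final 2 mM; aq. work-up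
Reagents that add atoms: none
Why: Nozaki–Hiyama–Kishi reaction: zerovalent nickel, formed from NiCl2 by CrCl2, inserts into the C7–OTf bond of the vinylogous acyl triflate, the alkenylnickel transmetallates to trivalent chromium and the alkenylchromium adds to the C8 aldehyde. The closest precedent is the macrocyclising coupling of alkenyl triflates or iodides with aldehydes under the same reagents, medium rings included. The one ring formed is the ten-membered carbocycle C1–C10, closed by 10-exo-trig 1,2-addition at C7–C8 on a chain already bent by the cis arms of the oxolane and by the E enol-lactone alkene that holds C4 and C7 syn. The new stereocentre C8 is set under substrate control: with the C10 methyl pseudo-equatorial and the carbonyl oxygen turned to the outside of the forming ring, the alkenyl carbon should reach the aldehyde face that gives the 8S carbinol (oxygen syn to the C10 methyl in the extended C10–C9–C8 chain), which is a prediction and not a certainty. The step needs insertion at C7–OTf and addition to the aldehyde in the presence of ketal, lactone and silyl ether, which the non-basic alkenylchromium allows, and it needs ring closure to outrun oligomerisation and protodemetallation, which slow addition at high dilution addresses; the only β-heteroatom of the alkenylmetal, the lactone oxygen on sp2 C6, could leave only by forming a cumulene, so β-elimination is not expected, and the C13 silyl ether offers zerovalent nickel no allylic ester to ionise.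

Step 18
Reactants: 29 [(tert-butyldimethylsilyl)oxy]acetaldehyde; 30 ethyl 2-(triphenylphosphoranylidene)propanoate
Product: 31 ethyl (2E)-4-[(tert-butyldimethylsilyl)oxy]-2-methylbut-2-enoate
Conditions: CH2Cl2, rt
Reagents that add atoms: none
Why: Wittig olefination with the stabilised α-methyl ylide should give the E trisubstituted enoate (ester trans to the CH2O group).

Step 19
Reactants: 31 ethyl (2E)-4-[(tert-butyldimethylsilyl)oxy]-2-methylbut-2-enoate
Product: 33 (2E)-4-[(tert-butyldimethylsilyl)oxy]-2-methylbut-2-enoic acid, via lithium carboxylate 32 (not isolated)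
Conditions: LiOH, THF/H2O, rt; then 1 M HCl to pH 4, 0 °C
Reagents that add atoms: lithium hydroxide, [Li+].[OH-]
Why: Ester saponification at room temperature, which the primary silyl ether tolerates, followed by careful acidification to the free acid.

Step 20
Reactants: 28 tricyclic C8 alcohol; 33 silyl-protected hydroxytiglic acid
Product: 35 C8 ester of 28, via mixed anhydride 34 (not isolated)
Conditions: 2,4,6-trichlorobenzoyl chloride, Et3N, THF, rt; then 28, DMAP, toluene, rt
Reagents that add atoms: none
Why: Yamaguchi esterification in which the mixed anhydride acylates the hindered secondary C8 hydroxyl under DMAP catalysis with retention at C8, and the E geometry of the tiglate is the stable one.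

Step 21
Reactants: 35 C8 ester
Product: 36 C13 primary alcohol
Conditions: pyridinium p-toluenesulfonate (cat.), MeOH/CH2Cl2, 0 °C
Reagents that add atoms: none
Why: Acid-catalysed methanolysis removes the primary triethylsilyl ether much faster than the primary tert-butyldimethylsilyl ether, and the methyl ketal can only exchange with the solvent.

Step 22
Reactants: 36 C13 primary alcohol
Product: 37 C13 acetate
Conditions: Ac2O, pyridine, CH2Cl2, 0 °C → rt
Reagents that add atoms: acetic anhydride, CC(=O)OC(C)=O
Why: Acetylation of the only free hydroxyl, the primary allylic C13 alcohol, with acetic anhydride and pyridine.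

Step 23
Reactants: 37 C13 acetate
Product: 38 target CNP0154520.1
Conditions: 0.2 M aq. HCl, THF, 0 °C → rt
Reagents that add atoms: water, O
Why: Dilute aqueous acid hydrolyses the methyl ketal through the bridgehead oxocarbenium ion to the hemiketal, whose C1 configuration is dictated by the oxygen bridge, and cleaves the remaining silyl ether, while the allylic acetate and the two esters should survive.

**Compound list**

1 | (R)-linalool, (3R)-3,7-dimethylocta-1,6-dien-3-ol | C=C[C@](C)(O)CCC=C(C)C | starting material
2 | triethyl{[(3R)-3,7-dimethylocta-1,6-dien-3-yl]oxy}silane | C=C[C@](C)(O[Si](CC)(CC)CC)CCC=C(C)C | intermediate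
3 | 5,5-dimethyl-3-[(3R)-3-methyl-3-[(triethylsilyl)oxy]pent-4-en-1-yl]-1,2,4-trioxolane (ozonide, not isolated) | C=C[C@](C)(O[Si](CC)(CC)CC)CCC1OOC(C)(C)O1 | intermediate
4 | (4R)-4-methyl-4-[(triethylsilyl)oxy]hex-5-enal | C=C[C@](C)(O[Si](CC)(CC)CC)CCC=O | intermediate
5 | (E)-crotylboronic acid pinacol ester | C/C=C/CB1OC(C)(C)C(C)(C)O1 | starting material
6 | (3R,4S,7R)-3,7-dimethyl-7-[(triethylsilyl)oxy]nona-1,8-dien-4-ol | C=C[C@](C)(O[Si](CC)(CC)CC)CC[C@H](O)[C@H](C)C=C | intermediate
7 | C8-alkyl, C1-O bis(9-borabicyclo[3.3.1]nonan-9-yl) adduct of 6 (not isolated) | C=C[C@](C)(O[Si](CC)(CC)CC)CC[C@H](OB1C2CCCC1CCC2)[C@H](C)CCB1C2CCCC1CCC2 | intermediate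
8 | (3R,4S,7R)-3,7-dimethyl-7-[(triethylsilyl)oxy]non-8-ene-1,4-diol | C=C[C@](C)(O[Si](CC)(CC)CC)CC[C@H](O)[C@H](C)CCO | intermediate
9 | (3R,4S,7R)-1-[(4-methoxyphenyl)methoxy]-3,7-dimethyl-7-[(triethylsilyl)oxy]non-8-en-4-ol | C=C[C@](C)(O[Si](CC)(CC)CC)CC[C@H](O)[C@H](C)CCOCc1ccc(OC)cc1 | intermediate
10 | (3R,7R)-1-[(4-methoxyphenyl)methoxy]-3,7-dimethyl-7-[(triethylsilyl)oxy]non-8-en-4-one | C=C[C@](C)(O[Si](CC)(CC)CC)CCC(=O)[C@H](C)CCOCc1ccc(OC)cc1 | intermediate
11 | (2R,5S)-2-ethenyl-5-methoxy-5-[(2R)-4-[(4-methoxyphenyl)methoxy]butan-2-yl]-2-methyloxolane | C=C[C@@]1(C)CC[C@](OC)(O1)[C@H](C)CCOCc2ccc(OC)cc2 | intermediate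
12 | 3-{(2R,5S)-5-methoxy-5-[(2R)-4-[(4-methoxyphenyl)methoxy]butan-2-yl]-2-methyloxolan-2-yl}-1,2,4-trioxolane (ozonide, not isolated) | C1(OCOO1)[C@@]2(C)CC[C@](OC)(O2)[C@H](C)CCOCc3ccc(OC)cc3 | intermediate
13 | (2R,5S)-5-methoxy-5-[(2R)-4-[(4-methoxyphenyl)methoxy]butan-2-yl]-2-methyloxolane-2-carbaldehyde | O=C[C@@]1(C)CC[C@](OC)(O1)[C@H](C)CCOCc2ccc(OC)cc2 | intermediate
14 | tetronic acid, 4-hydroxyfuran-2(5H)-one | OC1=CC(=O)OC1 | starting material
15 | allyl tetronate, 4-(prop-2-en-1-yloxy)furan-2(5H)-one | C=CCOC1=CC(=O)OC1 | intermediate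
16 | lithium 4-(prop-2-en-1-yloxy)furan-2-olate (not isolated) | [Li+].[O-]c1cc(OCC=C)co1 | intermediate
17 | 5-[hydroxy{(2R,5S)-5-methoxy-5-[(2R)-4-[(4-methoxyphenyl)methoxy]butan-2-yl]-2-methyloxolan-2-yl}methyl]-4-(prop-2-en-1-yloxy)furan-2(5H)-one, mixture at the carbinol carbon and C5 of the furanone | C=CCOC1=CC(=O)OC1C(O)[C@@]2(C)CC[C@](OC)(O2)[C@H](C)CCOCc3ccc(OC)cc3 | intermediate
18 | methanesulfonate of 17 at the carbinol oxygen (not isolated) | C=CCOC1=CC(=O)OC1C(OS(C)(=O)=O)[C@@]2(C)CC[C@](OC)(O2)[C@H](C)CCOCc3ccc(OC)cc3 | intermediate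
19 | (5Z)-5-{[(2R,5S)-5-methoxy-5-[(2R)-4-[(4-methoxyphenyl)methoxy]butan-2-yl]-2-methyloxolan-2-yl]methylidene}-4-(prop-2-en-1-yloxy)furan-2(5H)-one | C1=C(OCC=C)/C(=C/[C@@]2(C)CC[C@](OC)(O2)[C@H](C)CCOCc3ccc(OC)cc3)OC1=O | intermediate
20 | 3-lithio derivative of 19 (C11 alkenyllithium, not isolated) | [Li]C1=C(OCC=C)/C(=C/[C@@]2(C)CC[C@](OC)(O2)[C@H](C)CCOCc3ccc(OC)cc3)OC1=O | intermediate
21 | lithium alkoxide of the 3-(hydroxymethyl) derivative of 19 (not isolated) | [Li+].[O-]CC1=C(OCC=C)/C(=C/[C@@]2(C)CC[C@](OC)(O2)[C@H](C)CCOCc3ccc(OC)cc3)OC1=O | intermediate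
22 | (5Z)-5-{[(2R,5S)-5-methoxy-5-[(2R)-4-[(4-methoxyphenyl)methoxy]butan-2-yl]-2-methyloxolan-2-yl]methylidene}-4-(prop-2-en-1-yloxy)-3-{[(triethylsilyl)oxy]methyl}furan-2(5H)-one | CC[Si](CC)(CC)OCC1=C(OCC=C)/C(=C/[C@@]2(C)CC[C@](OC)(O2)[C@H](C)CCOCc3ccc(OC)cc3)OC1=O | intermediate
23 | triethylammonium salt of the Z-ylidene 3-{[(triethylsilyl)oxy]methyl}tetronic acid (not isolated) | CC[NH+](CC)CC.CC[Si](CC)(CC)OCC1=C([O-])/C(=C/[C@@]2(C)CC[C@](OC)(O2)[C@H](C)CCOCc3ccc(OC)cc3)OC1=O | intermediate
24 | (2Z)-2-{[(2R,5S)-5-methoxy-5-[(2R)-4-[(4-methoxyphenyl)methoxy]butan-2-yl]-2-methyloxolan-2-yl]methylidene}-5-oxo-4-{[(triethylsilyl)oxy]methyl}-2,5-dihydrofuran-3-yl trifluoromethanesulfonate | CC[Si](CC)(CC)OCC1=C(OS(=O)(=O)C(F)(F)F)/C(=C/[C@@]2(C)CC[C@](OC)(O2)[C@H](C)CCOCc3ccc(OC)cc3)OC1=O | intermediate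
25 | (2E) isomer of 24 | CC[Si](CC)(CC)OCC1=C(OS(=O)(=O)C(F)(F)F)/C(=C\[C@@]2(C)CC[C@](OC)(O2)[C@H](C)CCOCc3ccc(OC)cc3)OC1=O | intermediate
26 | (2E)-2-{[(2R,5S)-5-[(2R)-4-hydroxybutan-2-yl]-5-methoxy-2-methyloxolan-2-yl]methylidene}-5-oxo-4-{[(triethylsilyl)oxy]methyl}-2,5-dihydrofuran-3-yl trifluoromethanesulfonate | CC[Si](CC)(CC)OCC1=C(OS(=O)(=O)C(F)(F)F)/C(=C\[C@@]2(C)CC[C@](OC)(O2)[C@H](C)CCO)OC1=O | intermediate
27 | (2E)-2-{[(2R,5S)-5-methoxy-2-methyl-5-[(2R)-4-oxobutan-2-yl]oxolan-2-yl]methylidene}-5-oxo-4-{[(triethylsilyl)oxy]methyl}-2,5-dihydrofuran-3-yl trifluoromethanesulfonate | CC[Si](CC)(CC)OCC1=C(OS(=O)(=O)C(F)(F)F)/C(=C\[C@@]2(C)CC[C@](OC)(O2)[C@H](C)CC=O)OC1=O | intermediate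
28 | (1S,4R,5E,8S,10R)-1,4-epoxy-8-hydroxy-1-methoxy-13-[(triethylsilyl)oxy]germacra-5,7(11)-dien-12,6-olide | CC[Si](CC)(CC)OCC1=C2/C(=C\[C@@]3(C)CC[C@](OC)(O3)[C@H](C)C[C@@H]2O)OC1=O | intermediate
29 | [(tert-butyldimethylsilyl)oxy]acetaldehyde | CC(C)(C)[Si](C)(C)OCC=O | starting material
30 | ethyl 2-(triphenylphosphoranylidene)propanoate | CCOC(=O)C(C)=P(c1ccccc1)(c1ccccc1)c1ccccc1 | starting material
31 | ethyl (2E)-4-[(tert-butyldimethylsilyl)oxy]-2-methylbut-2-enoate | CCOC(=O)/C(C)=C/CO[Si](C)(C)C(C)(C)C | intermediate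
32 | lithium (2E)-4-[(tert-butyldimethylsilyl)oxy]-2-methylbut-2-enoate (not isolated) | [Li+].[O-]C(=O)/C(C)=C/CO[Si](C)(C)C(C)(C)C | intermediate
33 | (2E)-4-[(tert-butyldimethylsilyl)oxy]-2-methylbut-2-enoic acid | OC(=O)/C(C)=C/CO[Si](C)(C)C(C)(C)C | intermediate
34 | (2E)-4-[(tert-butyldimethylsilyl)oxy]-2-methylbut-2-enoic 2,4,6-trichlorobenzoic anhydride (not isolated) | O=C(OC(=O)/C(C)=C/CO[Si](C)(C)C(C)(C)C)c1c(Cl)cc(Cl)cc1Cl | intermediate
35 | (1S,4R,5E,8S,10R)-8-{[(2E)-4-[(tert-butyldimethylsilyl)oxy]-2-methylbut-2-enoyl]oxy}-1,4-epoxy-1-methoxy-13-[(triethylsilyl)oxy]germacra-5,7(11)-dien-12,6-olide | CC[Si](CC)(CC)OCC1=C2/C(=C\[C@@]3(C)CC[C@](OC)(O3)[C@H](C)C[C@@H]2OC(=O)/C(C)=C/CO[Si](C)(C)C(C)(C)C)OC1=O | intermediate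
36 | 13-hydroxy analogue of 35 (C13–OH free) | OCC1=C2/C(=C\[C@@]3(C)CC[C@](OC)(O3)[C@H](C)C[C@@H]2OC(=O)/C(C)=C/CO[Si](C)(C)C(C)(C)C)OC1=O | intermediate
37 | 13-acetoxy analogue of 35 (C13–OAc, C1–OMe, side-chain silyl ether) | CC(=O)OCC1=C2/C(=C\[C@@]3(C)CC[C@](OC)(O3)[C@H](C)C[C@@H]2OC(=O)/C(C)=C/CO[Si](C)(C)C(C)(C)C)OC1=O | intermediate
38 | CNP0154520.1, (1S,4R,5E,8S,10R)-13-acetoxy-1,4-epoxy-1-hydroxy-8-{[(2E)-4-hydroxy-2-methylbut-2-enoyl]oxy}germacra-5,7(11)-dien-12,6-olide | CC(=O)OCC1=C2/C(=C\[C@@]3(C)CC[C@](O)(O3)[C@H](C)C[C@@H]2OC(=O)/C(C)=C/CO)OC1=O | target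

**Step count and risk**

Total step count: 23 (steps 1–8 to the oxolane aldehyde, step 9 for the tetronate, steps 10–17 to the tricycle, steps 18–19 for the side-chain acid, steps 20–23 for the end game).
Longest linear sequence: 20 steps (steps 1–8, 10–17, 20–23).

The three steps most likely to fail:

1. Step 17 (ring closure). Ten-membered closure is slow, so intermolecular coupling and protodemetallation of the alkenylmetal can compete, and the alkenylchromium may add to the other face of the aldehyde. The fallback for the facial problem sets out from 27 and returns at 28. The cyclisation is accepted with whichever facial sense it shows; if it delivers the 8R carbinol F1, the C8 epimer of 28, then F1 is oxidised with Dess–Martin periodinane to the C8 ketone F2, an enone conjugated to the butenolide. F2 is then reduced under reagent control with borane and the (R)-2-methyl-oxazaborolidine (Corey–Bakshi–Shibata reduction), which, with the sp2 carbon C7 acting as the large substituent, is expected to deliver the 8S carbinol 28.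

2. Step 14 (Z to E photoisomerisation). The photostationary mixture may be poor in the strained E isomer, the dienolide may degrade on long irradiation, and the E isomer may revert on handling. The fallback sets out from 17 and returns at 25. The aldol diastereomers of 17 with unlike configuration at C5 and C6 (5R,6S and 5S,6R) are separated and dehydrated with DIAD and PPh3, conditions under which γ-(α-hydroxyalkyl)butenolides undergo stereospecific anti-elimination, to give directly the E-ylidene allyl tetronate F3. F3 is taken through the chemistry of steps 12 and 13: lithiation with LiN(iPr)2 gives the C11 alkenyllithium F4, formaldehyde converts F4 into the lithium alkoxide F5, TESCl silylates F5 to the E-ylidene C13 silyl ether F6, deallylation of F6 with Pd(PPh3)4 and triethylammonium formate gives the E-ylidene triethylammonium tetronate F7, and triflation of F7 with Tf2O gives 25.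

3. Step 12 (C11 hydroxymethylation). The amide base may deprotonate the allyloxy methylene or add to the dienolide instead of metallating C11 cleanly, and the alkenyllithium may not survive until formaldehyde arrives. The fallback sets out from 19 and returns at 22. Electrophilic iodination of the electron-rich C11 position with N-iodosuccinimide in MeCN gives the C11 iodide F8. Iodine–magnesium exchange on F8 with iPrMgCl·LiCl at −40 °C gives the C11 alkenylmagnesium chloride F9. F9 adds to formaldehyde to give the magnesium alkoxide F10, and F10 is silylated with TESCl to 22.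

**Further compounds**

F1 | step 17 | (1S,4R,5E,8R,10R)-1,4-epoxy-8-hydroxy-1-methoxy-13-[(triethylsilyl)oxy]germacra-5,7(11)-dien-12,6-olide (C8 epimer of 28) | CC[Si](CC)(CC)OCC1=C2/C(=C\[C@@]3(C)CC[C@](OC)(O3)[C@H](C)C[C@H]2O)OC1=O
F2 | step 17 | (1S,4R,5E,10R)-1,4-epoxy-1-methoxy-8-oxo-13-[(triethylsilyl)oxy]germacra-5,7(11)-dien-12,6-olide | CC[Si](CC)(CC)OCC1=C2/C(=C\[C@@]3(C)CC[C@](OC)(O3)[C@H](C)CC2=O)OC1=O
F3 | step 14 | (5E) isomer of 19 | C1=C(OCC=C)/C(=C\[C@@]2(C)CC[C@](OC)(O2)[C@H](C)CCOCc3ccc(OC)cc3)OC1=O
F4 | step 14 | 3-lithio derivative of F3 | [Li]C1=C(OCC=C)/C(=C\[C@@]2(C)CC[C@](OC)(O2)[C@H](C)CCOCc3ccc(OC)cc3)OC1=O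
F5 | step 14 | lithium alkoxide of the 3-(hydroxymethyl) derivative of F3 | [Li+].[O-]CC1=C(OCC=C)/C(=C\[C@@]2(C)CC[C@](OC)(O2)[C@H](C)CCOCc3ccc(OC)cc3)OC1=O
F6 | step 14 | (5E) isomer of 22 | CC[Si](CC)(CC)OCC1=C(OCC=C)/C(=C\[C@@]2(C)CC[C@](OC)(O2)[C@H](C)CCOCc3ccc(OC)cc3)OC1=O
F7 | step 14 | E-ylidene isomer of the triethylammonium tetronate 23 | CC[NH+](CC)CC.CC[Si](CC)(CC)OCC1=C([O-])/C(=C\[C@@]2(C)CC[C@](OC)(O2)[C@H](C)CCOCc3ccc(OC)cc3)OC1=O
F8 | step 12 | 3-iodo derivative of 19 | IC1=C(OCC=C)/C(=C/[C@@]2(C)CC[C@](OC)(O2)[C@H](C)CCOCc3ccc(OC)cc3)OC1=O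
F9 | step 12 | 3-(chloromagnesio) derivative of 19 | Cl[Mg]C1=C(OCC=C)/C(=C/[C@@]2(C)CC[C@](OC)(O2)[C@H](C)CCOCc3ccc(OC)cc3)OC1=O
F10 | step 12 | chloromagnesium alkoxide of the 3-(hydroxymethyl) derivative of 19 | Cl[Mg]OCC1=C(OCC=C)/C(=C/[C@@]2(C)CC[C@](OC)(O2)[C@H](C)CCOCc3ccc(OC)cc3)OC1=O
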